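The numbers in the tables were computed for substances that don't exist; the scatter is artificial.

The ratio I looked at first was Wednesday's other mono adduct at 1.00 h over its value at 4.00 h, 4.53, set against Sunday's 1.10 between 2.50 h and 5.00 h. I read each as a pseudo-first-order loss, with the coupling partner as the reagent that sets the constant.

| setting | Thursday's | Sunday's | Wednesday's | maple | larch | birch |
|---|---|---|---|---|---|---|
| substrate | 0.31 M | 0.31 M | 0.31 M | 0.31 M | 0.31 M | 0.31 M |
| coupling partner | 0.15 M | 0.38 M | 0.90 M | 0.155 M | 0.372 M | 0.775 M |
| remark | run made earlier | run made earlier | run made earlier |  |  |  |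
| time |  |  |  | 10 h | 10 h | 10 h |

| run | time / h | other mono adduct / % | mono adduct / % |
|---|---|---|---|
| Thursday's | 0.417 | 4.4 | 9.4 |
| Thursday's | 1.33 | 7.5 | 16.7 |
| Thursday's | 2.50 | 9.7 | 20.2 |
| Thursday's | 4.00 | 9.3 | 21.7 |
| Thursday's | 5.00 | 8.4 | 23.2 |
| Sunday's | 0.417 | 8.6 | 23.0 |
| Sunday's | 1.33 | 13.1 | 34.7 |
| Sunday's | 2.50 | 12.4 | 36.0 |
| Sunday's | 4.00 | 11.9 | 38.1 |
| Sunday's | 5.00 | 11.3 | 37.9 |
| Wednesday's | 1.00 | 15.4 | 45.9 |
| Wednesday's | 2.00 | 10.4 | 43.6 |
| Wednesday's | 3.00 | 3.5 | 41.4 |
| Wednesday's | 4.00 | 3.4 | 36.3 |
| Wednesday's | 5.00 | 0.7 | 32.1 |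

(scatter of a reading: 1 percentage point)

- the earlier runs were read with a standard deviation of 1 percentage point

1. final other mono adduct, as a percentage of the substrate charged, for each flask in turn (maple, larch, birch)

The readings stop at 5.00 h, so each flask had to be carried on to 10 h. Larch is nearly Sunday's recipe, and I reached its number in two ways.

The first way used Sunday's own tail:

λ = 0.0372 /h, so larch ends at 9.38 %

The second way used Wednesday's steeper fall, with partner left counted in substrate charges. That count is the charge ratio minus the two adducts, and it is an upper bound because each adduct holds one partner and anything formed beyond them is not subtracted: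

λ = 0.504 /h, partner left at 2.00 h = 2.36

Dividing gave the quantity I carried, the loss constant per unit of partner: the hourly fractional loss of other mono adduct for each substrate charge of partner left.

κ = 0.213 /h

For larch, partner left = 0.708, so λ = 0.151 /h and the end is 5.32 %

The two ways parted. Sunday's fall of 1.1 points is smaller than the 1.4 points scatter of a difference of two readings, so the first way cheats, and I kept the second.

The forecast gave 8 %, 10.5 % and 2 %, holding that “the product levels freeze”. For larch that is higher than my figure.

The flasks gave 8.60 %, 6.07 % and 0.395 %, and the forecast's row was right within the tolerance.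

    substrate + coupling partner → mono adduct (k = 2.40 /M/h)
    coupling partner + mono adduct → double product (k = 0.230 /M/h)
    coupling partner + other mono adduct → double product (k = 1.10 /M/h)
    substrate + coupling partner → other mono adduct (k = 1.10 /M/h)
    2 substrate → homo dimer (k = 1.80 /M/h)

Between 5.00 h and 10.0 h, maple's other mono adduct went from 8.99 % to 8.60 % while its partner fell to 12.2 % of its charge. Over the same hours, larch's went from 9.92 % to 6.07 % with 23.4 % of its partner left and substrate down to 0.327 %. With the partner from these states, averaged over those hours, κ in larch was 0.297 /h. In birch, where the other mono adduct fell from 2.85 % to 0.395 %, it was 0.338 /h.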